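- If each passage, substrate to target and target to over-reacted product, takes one reagent, a substrate going all the way costs two. So I carried the spare reagent, the reagent charge less two per substrate charged 7.50 mM, which was positive for this flask and showed which charge would give out first.

all flasks: reagent in the second phase 37.5 mM
- amber: substrate 7.5 mM; run made earlier
- red: substrate 30 mM; run made earlier
- flask: substrate 15 mM; time 25 h; volume of the second phase over the first 0.50

| run | time / h | over-reacted product / % | target / % | substrate / % |
|---|---|---|---|---|
| amber | 1.50 | 99.1 | 0.1 | 0.3 |
| amber | 2.50 | 100.0 | 0.5 | 0 |
| amber | 4.00 | 99.8 | 0.2 | 0 |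
| amber | 6.00 | 99.3 | 0.4 | 0.4 |
| amber | 8.00 | 100.1 | 0.5 | 0.1 |
| amber | 12.0 | 99.8 | 0 | 0 |
| amber | 20.0 | 100.9 | 0 | 0.3 |
| red | 3.00 | 49.4 | 26.1 | 23.6 |
| red | 6.00 | 49.2 | 26.9 | 24.2 |
| red | 8.00 | 49.0 | 26.2 | 24.3 |
| red | 12.0 | 49.1 | 26.7 | 24.6 |
| red | 15.0 | 49.3 | 26.4 | 24.1 |
| red | 20.0 | 49.9 | 25.8 | 25.1 |

(standard deviation of a reading: 0.5 percentage points)

* why nothing more happens at 25 h, or that something still does (all of the substrate has reacted / forward and back rates have come level / it is still moving)
* the over-reacted product standing at 25 h, as a percentage of the substrate charged

- in the second phase: reagent in the second phase; everything else is in the first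
- charges count per volume of the first phase; a concentration in a rate is the amount of a species over the volume of its own phase; every rate counts per litre of the first phase
- the earlier runs hold the two phases in the same ratio of volumes as the flask asked about
- the reaction counts as stopped when no species that holds the substrate changes by six tenths of a point or more over the second half of the time

- The red run, with a spare of −22.5 mM, supported that count: its readings at 3.00 h added up to 37.5 mM of reagent used against a charge of 37.5 mM, and its later readings stayed near that level.
- Amber started fast, finishing before its first reading at 1.50 h. I took the rate to follow the reagent not yet used, so I reckoned it to fall by a factor 5.00 from start to finish in this flask and by 1.67 in the amber run.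
- Stretching amber's time by the ratio of their spares gave me 4.50 h, shorter than the 25 h allowed. I therefore expected substrate to be the limiting reagent and to be used up.
- The forecast said all of the substrate has reacted, with 99.7% (98.5% to 100.5%) of over-reacted product: “With less excess the flask runs slower, but 25 h is ample”.
- The flask gave 100% of over-reacted product at 25.0 h, and all of the substrate has reacted.

    substrate + reagent in the reaction phase → target (k = 0.100 L mol⁻¹ s⁻¹)
    reagent in the reaction phase ⇌ reagent in the second phase, rate k2*([reagent in the reaction phase] - [reagent in the second phase]/K2) per volume of the first phase (partition coefficient = 0.710, kL = 0.00350 s⁻¹)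
    reagent in the reaction phase + target → over-reacted product (k = 0.140 L mol⁻¹ s⁻¹)
    reagent in the reaction phase ⇌ dormant form (K = 1.00, k = 6.50 × 10⁻⁴ s⁻¹)

- The spare of 7.50 mM stood in this flask at 25.0 h as 3.18 mM of reagent in the reaction phase, 3.18 mM of dormant form and 1.13 mM of reagent in the second phase. A neighbouring flask with 38 mM of substrate had a spare of −38.5 mM; at 25.0 h it held 0% of its charge of reagent in the second phase and 36% of its substrate.

The data were generated by integration for an exercise, noise included.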